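**Retrosynthetic overview**

1. Endgame: the butenolide (C7, C8, C17, C19, O) and the ten-membered ring B are closed together in the last step by an intramolecular Nozaki–Hiyama–Kishi coupling (C7–C8) with lactonisation; the (Z)-enol triflate comes from a β-keto ester grown on C9/C8.
2. Ring A functionality: the 11,12-epoxide comes from hydroxyl-directed epoxidation of a C11=C12 olefin (C20 by cross-coupling of a regiodefined C11 enol triflate); the C14 acetate and the C2 carbinol come from one Evans–Tishchenko reduction; C3–C4 comes from alkylation of the C2 methyl ketone with a (Z)-allylic bromide (C4–C7).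
3. Ring A itself (C1, C10, C11, C12, C13, C14) is made by a catalytic asymmetric Diels–Alder reaction between a 1,4-bis(silyloxy)butadiene (C14=C13–C12=C11) and an (E)-α-methyl enone (C1=C10; acetyl = C2, C3). It forms C14–C1 and C11–C10 and sets the quaternary C1.
4. Enabling feature: in ring A the C14 oxygen stands next to quaternary C1 and cis to the carbonyl-derived C2 on C1, while C2 and C9 are trans on C1/C10. This is the retron of an endo [4+2] addition of a 1-oxygenated diene to an (E)-enone whose acyl carbon becomes C2. Ring order: A (step 6), then butenolide and ring B in one operation (step 22).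

Key step: step 6

Remark: briarane numbering (C1–C20) is used for positions; α is the face of ring A that carries O14, H10 and the C1–C2 bond, β the face that carries C15, the C10–C9 bond and the epoxide oxygen; the five starting materials are taken as catalogue compounds.

**Route**

Step 1
Reactants: 1 2-[(4-methoxybenzyl)oxy]acetaldehyde; 2 ethyl 2-[bis(2,2,2-trifluoroethoxy)phosphoryl]propanoate
Product: 4 ethyl (Z)-4-[(4-methoxybenzyl)oxy]-2-methylbut-2-enoate, via potassium phosphonate carbanion 3 (not isolated)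
Conditions: KN(SiMe3)2, 18-crown-6, THF, –78 °C; then 1
Reagents that add atoms: none
Why: Still–Gennari olefination, in which the electron-poor bis(trifluoroethyl) phosphonate with a dissociated potassium counter-ion eliminates kinetically and should give the (Z)-trisubstituted enoate that fixes the later C5=C6 geometry.

Step 2
Reactants: 4 ethyl (Z)-4-[(4-methoxybenzyl)oxy]-2-methylbut-2-enoate
Product: 5 (Z)-4-[(4-methoxybenzyl)oxy]-2-methylbut-2-en-1-ol
Conditions: iBu2AlH (2.2 equiv), CH2Cl2, –78 → 0 °C
Reagents that add atoms: none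
Why: Hydride reduction of the ester with iBu2AlH is a standard 1,2-reduction that leaves the (Z)-olefin and the PMB ether untouched.

Step 3
Reactants: 5 (Z)-4-[(4-methoxybenzyl)oxy]-2-methylbut-2-en-1-ol
Product: 6 (Z)-1-bromo-4-[(4-methoxybenzyl)oxy]-2-methylbut-2-ene
Conditions: CBr4, PPh3, CH2Cl2, 0 °C
Reagents that add atoms: carbon tetrabromide BrC(Br)(Br)Br
Why: Appel bromination replaces the primary allylic hydroxyl by SN2 attack on the alkoxyphosphonium ion, without allylic transposition or loss of the Z geometry.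

Step 4
Reactants: 7 3-[(tert-butyldiphenylsilyl)oxy]propanal; 8 3-(triphenyl-λ5-phosphanylidene)butan-2-one
Product: 9 (E)-6-[(tert-butyldiphenylsilyl)oxy]-3-methylhex-3-en-2-one
Conditions: toluene, 90 °C
Reagents that add atoms: none
Why: Wittig olefination with an acyl-stabilised, α-branched ylide is under thermodynamic control and should give the (E)-trisubstituted enone, whose geometry later becomes the trans ring fusion.

Step 5
Reactants: 10 (1E,3E)-buta-1,3-diene-1,4-diyl diacetate
Product: 12 (1E,3E)-1,4-bis(triethylsilyloxy)buta-1,3-diene, via dilithium dienediolate 11 (not isolated)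
Conditions: MeLi (4 equiv), THF, –20 → 0 °C; then Et3SiCl (4 equiv), –78 °C → rt
Reagents that add atoms: chlorotriethylsilane CC[Si](Cl)(CC)CC
Why: Cleavage of the two enol acetates with MeLi gives the bis-enolate with retention of both enol geometries, and O-silylation then gives the (E,E)-bis-silyl dienol ether.

Step 6
Reactants: 12 (1E,3E)-1,4-bis(triethylsilyloxy)buta-1,3-diene; 9 (E)-6-[(tert-butyldiphenylsilyl)oxy]-3-methylhex-3-en-2-one
Product: 13 ring-A methyl ketone 1-[6-{2-[(tert-butyldiphenylsilyl)oxy]ethyl}-1-methyl-2,5-bis(triethylsilyloxy)cyclohex-3-en-1-yl]ethanone [OSiEt3 on C14 and C11 α; acetyl on C1 α; C15 β; C9 chain on C10 β; C12=C13]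
Conditions: 1-(2-methylphenyl)-3,3-diphenyltetrahydro-1H,3H-pyrrolo[1,2-c][1,3,2]oxazaborole·HN(SO2CF3)2 (0.2 equiv, enantiomer chosen for the drawn configuration of 13), 12 (1.5 equiv), CH2Cl2, –78 → –40 °C
Reagents that add atoms: none
Why: Lewis-acid-catalysed Diels–Alder reaction: the cationic oxazaborolidine binds the acetyl oxygen of s-trans enone 9 and lowers its LUMO, and the electron-rich diene 12 adds across C1=C10 in a concerted, asynchronous, suprafacial [4+2] process that forms C14–C1 and C11–C10 together (closest known types: oxazaborolidinium-catalysed cycloadditions of α-methyl enals and of acyclic enones with silyloxy dienes, and the AlCl3-promoted cycloaddition of 3-methylpent-3-en-2-one). Ring A is closed by intermolecular cycloaddition of two components, so no ring-closure mode of a chain applies. C1 and C10: the (E) geometry of 9 is transferred suprafacially and gives the trans relation of C2 and C9, with C15 on the β face of the new quaternary C1. C14 and the temporary C11 centre: the (E,E) geometry of 12 and the endo orientation of the coordinated acetyl group place both silyloxy groups cis to C2. Absolute configuration: the aryl group of the chiral catalyst shields one face of the bound enone. The step needs endo and π-facial selectivity only, because the C2h symmetry of 12 removes any regiochemical question and coordination of the Lewis acid to the acetyl group secures the endo mode.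

Step 7
Reactants: 13 ring-A methyl ketone; 6 (Z)-1-bromo-4-[(4-methoxybenzyl)oxy]-2-methylbut-2-ene
Product: 15 ring-A ketone with the C3–C7 chain [C2(=O)CH2CH2C(CH3)=CHCH2OPMB; (Z) at C5=C6; ring A as in 13], via lithium enolate 14 (not isolated)
Conditions: LiN(iPr)2 (1.05 equiv), THF, –78 °C; then 6, DMPU, –78 → –30 °C
Reagents that add atoms: none
Why: Kinetic enolate alkylation: C1 is quaternary, so the acetyl methyl (C3) is the only enolisable position, and the single enolate is C-alkylated by the allylic bromide in an SN2 reaction that forms C3–C4 without creating a stereocenter.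

Step 8
Reactants: 15 ring-A ketone with the C3–C7 chain
Product: 16 diol ketone [C14 OH α; C11 OH α; C12=C13; C2 ketone; C8 OTBDPS; C7 OPMB]
Conditions: pyridinium p-toluenesulfonate (0.2 equiv), MeOH/CH2Cl2, 0 °C
Reagents that add atoms: none
Why: Acid-catalysed methanolysis cleaves the two secondary allylic triethylsilyl ethers far faster than the primary tert-butyldiphenylsilyl ether or the PMB ether.

Step 9
Reactants: 16 diol ketone
Product: 17 C14 acetate with free C2 carbinol [O14 acetyl; C2 OH 1,3-anti to O14 as in the target; C11 OH α; C12=C13]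
Conditions: SmI2 (0.3 equiv), CH3CHO (8 equiv), THF, –10 °C
Reagents that add atoms: acetaldehyde CC=O
Why: Evans–Tishchenko reduction: the C14 hydroxyl forms a hemiacetal with acetaldehyde on trivalent samarium and delivers its hydride intramolecularly to the C2 ketone through a chair transition state with C13 and C3 equatorial, which should set the 1,3-anti C2 carbinol and leave the acetyl group on O14, while the C11 hydroxyl is not β to a ketone and cannot take part.

Step 10
Reactants: 17 C14 acetate with free C2 carbinol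
Product: 18 enone [C11 ketone conjugated with C12=C13; C14 OAc; C2 OH]
Conditions: MnO2 (15 equiv), CH2Cl2, rt
Reagents that add atoms: none
Why: Allylic oxidation with MnO2 converts only the allylic C11 alcohol, so the hindered saturated C2 carbinol survives.

Step 11
Reactants: 18 enone
Product: 19 senecioate enone [C2 O-(3-methylbut-2-enoyl); C14 OAc; C11 ketone; C12=C13]
Conditions: 3-methylbut-2-enoyl chloride (3 equiv), pyridine, 4-(dimethylamino)pyridine (0.2 equiv), CH2Cl2, 0 °C → rt
Reagents that add atoms: 3-methylbut-2-enoyl chloride CC(C)=CC(Cl)=O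
Why: Nucleophile-catalysed acylation of the only free hydroxyl, run in the weak base pyridine so that the senecioyl unit is not deconjugated through a vinylketene.

Step 12
Reactants: 19 senecioate enone
Product: 21 C11 enol triflate [C11(OSO2CF3)=C12; C13 now CH2; other groups as in 19], via lithium C11 enolate 20 (not isolated)
Conditions: LiBH(sBu)3 (1.05 equiv), THF, –78 °C; then N-(5-chloropyridin-2-yl)bis(trifluoromethanesulfonyl)imide, –78 → 0 °C
Reagents that add atoms: N-(5-chloropyridin-2-yl)bis(trifluoromethanesulfonyl)imide FC(F)(F)S(=O)(=O)N(c1ccc(Cl)cn1)S(=O)(=O)C(F)(F)F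
Why: Conjugate reduction of the β-unsubstituted cyclohexenone with the hindered borohydride gives the C11–C12 enolate regiospecifically, and O-sulfonylation traps it as the enol triflate (reductive enolate trapping), with no new stereocenter.

Step 13
Reactants: 21 C11 enol triflate
Product: 22 C11-methyl olefin [C11(CH3)=C12; C14 OAc; C2 O-senecioyl; C8 OTBDPS; C7 OPMB]
Conditions: MeZnCl (2 equiv), Pd(PPh3)4 (0.05 equiv), THF, rt → 45 °C
Reagents that add atoms: methylzinc chloride C[Zn]Cl
Why: Negishi cross-coupling of the enol triflate installs C20 on C11 with the olefin fixed at C11=C12, and the organozinc reagent tolerates the acetate and senecioate esters.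

Step 14
Reactants: 22 C11-methyl olefin
Product: 23 C8 primary alcohol [C10–CH2CH2OH; otherwise as 22]
Conditions: Bu4NF, AcOH (1:1, 3 equiv), THF, 0 °C → rt
Reagents that add atoms: none
Why: Fluoride cleavage of the silyl ether, buffered with acetic acid so that the esters neither migrate nor hydrolyse.

Step 15
Reactants: 23 C8 primary alcohol
Product: 24 11β,12β-epoxy alcohol [epoxide oxygen β; C20 α; C8 OH]
Conditions: VO(acac)2 (0.05 equiv), t-BuOOH (1.5 equiv), 2,6-lutidine (0.2 equiv), CH2Cl2, 0 °C → rt
Reagents that add atoms: tert-butyl hydroperoxide CC(C)(C)OO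
Why: Vanadium-catalysed hydroxyl-directed epoxidation of a bishomoallylic alcohol: the vanadate ester of the C8 hydroxyl is held on the β face by the C10–C9 bond and delivers oxygen to that face of C11=C12 only, which sets C11 and C12 and leaves the remote C5=C6 and senecioate olefins untouched.

Step 16
Reactants: 24 11β,12β-epoxy alcohol
Product: 25 epoxy aldehyde [C8 CHO]
Conditions: Dess–Martin periodinane, NaHCO3, CH2Cl2, 0 °C → rt
Reagents that add atoms: none
Why: Dess–Martin oxidation under bicarbonate buffer gives the aldehyde without opening the acid-sensitive epoxide.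

Step 17
Reactants: 25 epoxy aldehyde
Product: 26 β-hydroxy ester [C9H2–C8H(OH)–C17H(CH3)–CO2CH3; mixture at C8 and C17]
Conditions: methyl propanoate, LiN(iPr)2, THF, –78 °C; then 25, –78 °C, 15 min
Reagents that add atoms: methyl propanoate (used as its lithium enolate) CCC(=O)OC
Why: Aldol addition of an ester enolate, which at –78 °C attacks the aldehyde far faster than the acetate or senecioate; the two new stereocenters are erased in steps 18 and 19, so the mixture is carried on.

Step 18
Reactants: 26 β-hydroxy ester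
Product: 27 β-keto ester [C8 ketone; C17H(CH3)CO2CH3]
Conditions: Dess–Martin periodinane, NaHCO3, CH2Cl2, rt
Reagents that add atoms: none
Why: Dess–Martin oxidation of the secondary carbinol to the β-keto ester under neutral conditions.

Step 19
Reactants: 27 β-keto ester
Product: 29 (Z)-enol triflate [C8(OSO2CF3)=C17(CH3)CO2CH3; triflate cis to the ester], via lithium chelated enolate 28 (not isolated)
Conditions: LiN(SiMe3)2 (1.05 equiv), THF, –78 °C; then N-(5-chloropyridin-2-yl)bis(trifluoromethanesulfonyl)imide, –78 → 0 °C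
Reagents that add atoms: N-(5-chloropyridin-2-yl)bis(trifluoromethanesulfonyl)imide FC(F)(F)S(=O)(=O)N(c1ccc(Cl)cn1)S(=O)(=O)C(F)(F)F
Why: O-sulfonylation of the lithium-chelated (Z)-enolate of the β-keto ester places the triflate cis to the ester, the geometry needed for lactonisation after the coupling.

Step 20
Reactants: 29 (Z)-enol triflate
Product: 30 C7 allylic alcohol [(Z)-C4H2–C5(CH3)=C6H–C7H2OH]
Conditions: DDQ (1.3 equiv), CH2Cl2/pH 7 phosphate buffer, 0 °C
Reagents that add atoms: none
Why: Oxidative PMB cleavage with DDQ (hydride abstraction to the benzylic oxocarbenium ion, then hydrolysis) under buffered conditions that spare the epoxide, the enol triflate and the esters.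

Step 21
Reactants: 30 C7 allylic alcohol
Product: 31 (Z)-enal [C7 CHO cis to C4 across C5=C6]
Conditions: Dess–Martin periodinane, NaHCO3, CH2Cl2, 0 °C; used at once
Reagents that add atoms: none
Why: Dess–Martin oxidation of the allylic alcohol under buffered, non-isomerising conditions should keep the Z geometry of the enal.

Step 22
Reactants: 31 (Z)-enal
Product: 33 Malayenolide D, via ten-membered chromium alkoxide 32 (not isolated)
Conditions: CrCl2 (15 equiv), NiCl2 (0.1 equiv), degassed DMF/THF, rt, 1 mM, slow addition of 31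
Reagents that add atoms: none
Why: Nozaki–Hiyama–Kishi reaction: zerovalent nickel inserts into the alkenyl triflate, transmetalation gives the alkenylchromium species, which adds 1,2 to the aldehyde at high dilution and closes ring B through C7–C8, and the alkoxide then lactonises onto the cis methyl ester to give the butenolide; C7 is set under substrate control, the configuration drawn being that expected from attack on the outer face of the (Z)-enal held by trans-fused ring A.

**Compound list**

1 | 2-[(4-methoxybenzyl)oxy]acetaldehyde | O=CCOCc1ccc(OC)cc1 | starting material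
2 | ethyl 2-[bis(2,2,2-trifluoroethoxy)phosphoryl]propanoate | CCOC(=O)C(C)P(=O)(OCC(F)(F)F)OCC(F)(F)F | starting material
3 | potassium carbanion of phosphonate 2 (not isolated) | [K+].CCOC(=O)[C-](C)P(=O)(OCC(F)(F)F)OCC(F)(F)F | intermediate
4 | ethyl (Z)-4-[(4-methoxybenzyl)oxy]-2-methylbut-2-enoate | CCOC(=O)/C(C)=C\COCc1ccc(OC)cc1 | intermediate
5 | (Z)-4-[(4-methoxybenzyl)oxy]-2-methylbut-2-en-1-ol | OC/C(C)=C\COCc1ccc(OC)cc1 | intermediate
6 | (Z)-1-bromo-4-[(4-methoxybenzyl)oxy]-2-methylbut-2-ene | BrC/C(C)=C\COCc1ccc(OC)cc1 | intermediate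
7 | 3-[(tert-butyldiphenylsilyl)oxy]propanal | O=CCCO[Si](c1ccccc1)(c1ccccc1)C(C)(C)C | starting material
8 | 3-(triphenyl-λ5-phosphanylidene)butan-2-one | CC(=O)C(C)=P(c1ccccc1)(c1ccccc1)c1ccccc1 | starting material
9 | (E)-6-[(tert-butyldiphenylsilyl)oxy]-3-methylhex-3-en-2-one | CC(=O)/C(C)=C/CCO[Si](c1ccccc1)(c1ccccc1)C(C)(C)C | intermediate
10 | (1E,3E)-buta-1,3-diene-1,4-diyl diacetate | CC(=O)O/C=C/C=C/OC(C)=O | starting material
11 | dilithium (1E,3E)-buta-1,3-diene-1,4-diolate (not isolated) | [Li+].[Li+].[O-]/C=C/C=C/[O-] | intermediate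
12 | (1E,3E)-1,4-bis(triethylsilyloxy)buta-1,3-diene | CC[Si](CC)(CC)O/C=C/C=C/O[Si](CC)(CC)CC | intermediate
13 | ring-A methyl ketone (Diels–Alder adduct; C14 and C11 OSiEt3 α, acetyl α, C15 β, C9 chain β, C12=C13) | CC[Si](CC)(CC)O[C@H]1C=C[C@@H](O[Si](CC)(CC)CC)[C@H](CCO[Si](c2ccccc2)(c2ccccc2)C(C)(C)C)[C@@]1(C)C(C)=O | intermediate
14 | lithium enolate of 13 (C2=C3; not isolated) | [Li+].CC[Si](CC)(CC)O[C@H]1C=C[C@@H](O[Si](CC)(CC)CC)[C@H](CCO[Si](c2ccccc2)(c2ccccc2)C(C)(C)C)[C@@]1(C)C([O-])=C | intermediate
15 | ring-A ketone with the (Z)-C3–C7 chain (C7 OPMB) | CC[Si](CC)(CC)O[C@H]1C=C[C@@H](O[Si](CC)(CC)CC)[C@H](CCO[Si](c2ccccc2)(c2ccccc2)C(C)(C)C)[C@@]1(C)C(=O)CC/C(C)=C\COCc3ccc(OC)cc3 | intermediate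
16 | diol ketone (C14 OH α, C11 OH α) | O[C@H]1C=C[C@@H](O)[C@H](CCO[Si](c2ccccc2)(c2ccccc2)C(C)(C)C)[C@@]1(C)C(=O)CC/C(C)=C\COCc3ccc(OC)cc3 | intermediate
17 | C14 acetate with C2 carbinol (1,3-anti) and C11 OH | CC(=O)O[C@H]1C=C[C@@H](O)[C@H](CCO[Si](c2ccccc2)(c2ccccc2)C(C)(C)C)[C@@]1(C)[C@@H](O)CC/C(C)=C\COCc3ccc(OC)cc3 | intermediate
18 | enone (C11 ketone, C12=C13) | CC(=O)O[C@H]1C=CC(=O)[C@H](CCO[Si](c2ccccc2)(c2ccccc2)C(C)(C)C)[C@@]1(C)[C@@H](O)CC/C(C)=C\COCc3ccc(OC)cc3 | intermediate
19 | senecioate enone (C2 O-senecioyl) | CC(=O)O[C@H]1C=CC(=O)[C@H](CCO[Si](c2ccccc2)(c2ccccc2)C(C)(C)C)[C@@]1(C)[C@@H](OC(=O)C=C(C)C)CC/C(C)=C\COCc3ccc(OC)cc3 | intermediate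
20 | lithium C11–C12 enolate (not isolated) | [Li+].CC(=O)O[C@H]1CC=C([O-])[C@H](CCO[Si](c2ccccc2)(c2ccccc2)C(C)(C)C)[C@@]1(C)[C@@H](OC(=O)C=C(C)C)CC/C(C)=C\COCc3ccc(OC)cc3 | intermediate
21 | C11 enol triflate (C11=C12) | CC(=O)O[C@H]1CC=C(OS(=O)(=O)C(F)(F)F)[C@H](CCO[Si](c2ccccc2)(c2ccccc2)C(C)(C)C)[C@@]1(C)[C@@H](OC(=O)C=C(C)C)CC/C(C)=C\COCc3ccc(OC)cc3 | intermediate
22 | C11-methyl olefin (C11(CH3)=C12) | CC(=O)O[C@H]1CC=C(C)[C@H](CCO[Si](c2ccccc2)(c2ccccc2)C(C)(C)C)[C@@]1(C)[C@@H](OC(=O)C=C(C)C)CC/C(C)=C\COCc3ccc(OC)cc3 | intermediate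
23 | C8 primary alcohol | CC(=O)O[C@H]1CC=C(C)[C@H](CCO)[C@@]1(C)[C@@H](OC(=O)C=C(C)C)CC/C(C)=C\COCc2ccc(OC)cc2 | intermediate
24 | 11β,12β-epoxy alcohol | CC(=O)O[C@H]1C[C@@H]2O[C@]2(C)[C@H](CCO)[C@@]1(C)[C@@H](OC(=O)C=C(C)C)CC/C(C)=C\COCc3ccc(OC)cc3 | intermediate
25 | epoxy aldehyde (C8 CHO) | CC(=O)O[C@H]1C[C@@H]2O[C@]2(C)[C@H](CC=O)[C@@]1(C)[C@@H](OC(=O)C=C(C)C)CC/C(C)=C\COCc3ccc(OC)cc3 | intermediate
26 | β-hydroxy ester (mixture at C8 and C17) | CC(=O)O[C@H]1C[C@@H]2O[C@]2(C)[C@H](CC(O)C(C)C(=O)OC)[C@@]1(C)[C@@H](OC(=O)C=C(C)C)CC/C(C)=C\COCc3ccc(OC)cc3 | intermediate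
27 | β-keto ester (C8 ketone; mixture at C17) | CC(=O)O[C@H]1C[C@@H]2O[C@]2(C)[C@H](CC(=O)C(C)C(=O)OC)[C@@]1(C)[C@@H](OC(=O)C=C(C)C)CC/C(C)=C\COCc3ccc(OC)cc3 | intermediate
28 | lithium (Z)-enolate of 27 (not isolated) | [Li+].CC(=O)O[C@H]1C[C@@H]2O[C@]2(C)[C@H](C/C([O-])=C(\C)C(=O)OC)[C@@]1(C)[C@@H](OC(=O)C=C(C)C)CC/C(C)=C\COCc3ccc(OC)cc3 | intermediate
29 | (Z)-C8 enol triflate (triflate cis to CO2CH3) | CC(=O)O[C@H]1C[C@@H]2O[C@]2(C)[C@H](C/C(OS(=O)(=O)C(F)(F)F)=C(\C)C(=O)OC)[C@@]1(C)[C@@H](OC(=O)C=C(C)C)CC/C(C)=C\COCc3ccc(OC)cc3 | intermediate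
30 | C7 allylic alcohol | CC(=O)O[C@H]1C[C@@H]2O[C@]2(C)[C@H](C/C(OS(=O)(=O)C(F)(F)F)=C(\C)C(=O)OC)[C@@]1(C)[C@@H](OC(=O)C=C(C)C)CC/C(C)=C\CO | intermediate
31 | (Z)-enal (C7 CHO) | CC(=O)O[C@H]1C[C@@H]2O[C@]2(C)[C@H](C/C(OS(=O)(=O)C(F)(F)F)=C(\C)C(=O)OC)[C@@]1(C)[C@@H](OC(=O)C=C(C)C)CC/C(C)=C\C=O | intermediate
32 | ten-membered C7 hydroxy ester (present as its chromium alkoxide, drawn as the alcohol; not isolated) | CC(=O)O[C@H]1C[C@@H]2O[C@]2(C)[C@@H]2C/C(=C(\C)C(=O)OC)[C@@H](O)/C=C(/C)CC[C@H](OC(=O)C=C(C)C)[C@@]12C | intermediate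
33 | Malayenolide D | CC(=O)O[C@H]1C[C@@H]2O[C@]2(C)[C@@H]2CC3=C(C)C(=O)O[C@H]3/C=C(/C)CC[C@H](OC(=O)C=C(C)C)[C@@]12C | target

**Step count and risks**

Total step count: 22. Longest linear sequence: 19 steps (steps 1–3, then 7–22).

Steps most likely to fail:

1. Step 6 (Diels–Alder). What may go wrong: slow cycloaddition between a 1,4-disubstituted diene and a trisubstituted enone, protodesilylation of the diene by the acidic catalyst, and weak π-facial discrimination, because an α-methyl ketone offers the catalyst no α-C–H contact. The sense of induction with 9 is therefore hard to predict, and the enantiomer of the catalyst that gives 13 has to be found by trial. Fallback (sets out from 7, returns at 13): aldehyde 7 is olefinated with 2-(triphenyl-λ5-phosphanylidene)propanal to (E)-5-[(tert-butyldiphenylsilyl)oxy]-2-methylpent-2-enal F1. α-Methyl enals are more reactive and are organised on the (R)-oxazaborolidinium catalyst through the formyl C–H contact, a different binding mode from that of ketone 9, so cycloaddition with 12 should give the ring-A aldehyde F2 with the same relative and absolute configuration as 13. Addition of MeMgBr gives the 1-hydroxyethyl compound F3 as a carbinol mixture, and Dess–Martin oxidation returns methyl ketone 13.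

2. Step 22 (ring closure). What may go wrong: attack of the alkenylchromium species on the other face of the aldehyde (C7 epimer), Z to E isomerisation of the enal before closure, and intermolecular coupling. Fallback for the facial problem (sets out from 31, returns at 33): the closure is accepted with whatever facial outcome it gives, and kinetic substrate control is replaced by correction after ring closure. The epimer, 7-epi-malayenolide D F6, is equilibrated through its 2-oxidofuran by γ-deprotonation of the butenolide with DBU in CH2Cl2, C7 being the only acidic stereocenter; 33 is separated and F6 is recycled.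

3. Step 15 (directed epoxidation). What may go wrong: slow oxygen transfer from a bishomoallylic vanadate to the trisubstituted olefin, and opening of the new epoxide at C11 by the C8 hydroxyl (tetrahydrofuran formation). Fallback (sets out from 23, returns at 27): the director is changed from the alcohol to the carboxylate. Alcohol 23 is oxidised with PhI(OAc)2 and catalytic TEMPO in aqueous MeCN to the C8 carboxylic acid F4. Iodolactonisation (I2, NaHCO3) should give the cis-fused γ-lactone, iodolactone F5, with the lactone oxygen on C11 from the β face and iodine on C12 α, trans-diaxial to it. The lithium enolate of methyl propanoate then opens the lactone in a Claisen acylation, and the liberated C11 alkoxide displaces the antiperiplanar iodide. This gives epoxy β-keto ester 27 directly and makes steps 16 to 18 unnecessary.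

**Further compounds**

F1 | step 6 | (E)-5-[(tert-butyldiphenylsilyl)oxy]-2-methylpent-2-enal | O=C/C(C)=C/CCO[Si](c1ccccc1)(c1ccccc1)C(C)(C)C
F2 | step 6 | ring-A aldehyde (as 13 with CHO in place of acetyl) | CC[Si](CC)(CC)O[C@H]1C=C[C@@H](O[Si](CC)(CC)CC)[C@H](CCO[Si](c2ccccc2)(c2ccccc2)C(C)(C)C)[C@@]1(C)C=O
F3 | step 6 | ring-A 1-hydroxyethyl compound (carbinol mixture) | CC[Si](CC)(CC)O[C@H]1C=C[C@@H](O[Si](CC)(CC)CC)[C@H](CCO[Si](c2ccccc2)(c2ccccc2)C(C)(C)C)[C@@]1(C)C(C)O
F4 | step 15 | C8 carboxylic acid of 23 | CC(=O)O[C@H]1CC=C(C)[C@H](CC(=O)O)[C@@]1(C)[C@@H](OC(=O)C=C(C)C)CC/C(C)=C\COCc2ccc(OC)cc2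
F5 | step 15 | iodolactone (C8 carboxylate oxygen on C11 β; iodine on C12 α) | CC(=O)O[C@H]1C[C@@H](I)[C@]2(C)OC(=O)C[C@@H]2[C@@]1(C)[C@@H](OC(=O)C=C(C)C)CC/C(C)=C\COCc3ccc(OC)cc3
F6 | step 22 | 7-epi-malayenolide D | CC(=O)O[C@H]1C[C@@H]2O[C@]2(C)[C@@H]2CC3=C(C)C(=O)O[C@@H]3/C=C(/C)CC[C@H](OC(=O)C=C(C)C)[C@@]12C
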